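**Overview**

- Retrosynthesis: the O1–C2 bond of the dihydrofuran is cut first, then three bonds of the central benzene ring (C3a–C7a, C4–C5, C7–C7a, a cyclobutenone/siloxyalkyne benzannulation), then C2–C3 (aldol) and the bond from C6 to the benzofuran (aryllithium addition to 3-ethoxycyclobutenone).
- Enabling feature: the ring C3a/C4/C5/C6/C7/C7a is a resorcinol whose oxygens on C4 and C7a flank C3a (the carbon carrying C3), with the benzofuran-2-yl group on C6 para to C3a. This locally symmetric 2,5-disubstituted resorcinol is what a 3-arylcyclobutenone and a siloxyalkyne deliver, and either oxygen can close the furan.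
- Forward order of rings: both outer benzene rings are bought, the benzofuran is made from 6-hydroxybenzofuran-3(2H)-one, the central benzene ring is formed in the benzannulation that also joins the two halves, and the dihydrofuran closes last.
- Stereochemistry: C3 (S) is the alpha carbon of an Evans syn aldol under (R)-4-benzyl-2-oxazolidinone control and is carried unchanged. C2 (S) is fixed at ring closure, trans to the C3 aryl group; cation capture and direct displacement with inversion lead to the same isomer.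

Key step: step 13

Remark on the chemistry: the five phenols are carried as triisopropylsilyl ethers and the carbinol as a tert-butyldimethylsilyl ether (TIPSO = triisopropylsilyloxy, TBSO = tert-butyldimethylsilyloxy), so the only deprotection is one buffered fluoride treatment at the end.

**Route**

Step 1
Reactants: 1 3,5-dihydroxyphenylacetic acid
Product: 3 [3,5-bis(TIPSO)phenyl]acetic acid, via silyl ester 2 (not isolated)
Conditions: TIPSCl (3.5 equiv), imidazole, DMF, rt; then K2CO3, THF/H2O, 0 °C; citric acid work-up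
Reagents that add atoms: triisopropylsilyl chloride, CC(C)[Si](Cl)(C(C)C)C(C)C
Why: Exhaustive O-silylation caps both phenols and the acid, and the silyl ester, far more labile than the hindered aryl silyl ethers, is then hydrolysed selectively by aqueous carbonate.

Step 2
Reactants: 3 [3,5-bis(TIPSO)phenyl]acetic acid; 4 (R)-4-benzyl-2-oxazolidinone
Product: 6 (R)-4-benzyl-3-{[3,5-bis(TIPSO)phenyl]acetyl}-2-oxazolidinone, via mixed pivalic anhydride 5 (not isolated)
Conditions: t-BuCOCl, Et3N, THF, −20 °C; then LiCl, 4, −20 °C to rt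
Reagents that add atoms: none
Why: N-acylation of the oxazolidinone through the mixed pivalic anhydride takes place at the less hindered arylacetyl carbonyl and avoids strong base on the acidic arylacetic CH2 group.

Step 3
Reactants: 7 4-hydroxybenzaldehyde
Product: 8 4-(TIPSO)benzaldehyde
Conditions: TIPSCl, imidazole, DMF, rt
Reagents that add atoms: triisopropylsilyl chloride, CC(C)[Si](Cl)(C(C)C)C(C)C
Why: Imidazole-promoted O-silylation of a phenol gives an aryl silyl ether that tolerates the boron triflate, hydride, organolithium and thermal steps ahead.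

Step 4
Reactants: 6 (R)-4-benzyl-3-{[3,5-bis(TIPSO)phenyl]acetyl}-2-oxazolidinone; 8 4-(TIPSO)benzaldehyde
Product: 11 (R)-4-benzyl-3-{(2R,3R)-2-[3,5-bis(TIPSO)phenyl]-3-hydroxy-3-[4-(TIPSO)phenyl]propanoyl}-2-oxazolidinone, via Z boron enolate 9 (not isolated), via boron aldolate 10 (not isolated)
Conditions: Bu2BOTf, i-Pr2NEt, CH2Cl2, −78 to 0 °C; 8, −78 to 0 °C; then pH 7 buffer, MeOH, 30% H2O2, 0 °C
Reagents that add atoms: none
Why: Evans syn aldol, in which the Z boron enolate reacts through a closed Zimmerman–Traxler chair on the face opposite the benzyl group of the (R)-auxiliary, setting the alpha carbon (future C3) as R and the carbinol carbon as R.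

Step 5
Reactants: 11 syn aldol adduct
Product: 12 (R)-4-benzyl-3-{(2R,3R)-2-[3,5-bis(TIPSO)phenyl]-3-(TBSO)-3-[4-(TIPSO)phenyl]propanoyl}-2-oxazolidinone
Conditions: TBSOTf, 2,6-lutidine, CH2Cl2, −78 to 0 °C
Reagents that add atoms: tert-butyldimethylsilyl triflate, CC(C)(C)[Si](C)(C)OS(=O)(=O)C(F)(F)F
Why: Silyl triflate/lutidine O-silylation of the secondary benzylic alcohol blocks retro-aldol cleavage and installs the group that is ionized later at ring closure.

Step 6
Reactants: 12 TBS-protected aldol imide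
Product: 13 (2S,3R)-2-[3,5-bis(TIPSO)phenyl]-3-(TBSO)-3-[4-(TIPSO)phenyl]propan-1-ol
Conditions: LiBH4, MeOH (1 equiv), Et2O, 0 °C
Reagents that add atoms: none
Why: Reductive cleavage of the N-acyl oxazolidinone with LiBH4 attacks the exocyclic carbonyl, releases auxiliary 4 for recovery and gives the primary alcohol without enolizing the alpha-aryl centre (the descriptor changes to S only through the priority rules).

Step 7
Reactants: 13 primary alcohol
Product: 14 (2R,3R)-2-[3,5-bis(TIPSO)phenyl]-3-(TBSO)-3-[4-(TIPSO)phenyl]propanal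
Conditions: Dess–Martin periodinane, CH2Cl2, 0 °C to rt; filtered cold and used at once
Reagents that add atoms: none
Why: Dess–Martin oxidation is base-free and fast at 0 °C, so the configurationally labile alpha-aryl aldehyde is formed under neutral to weakly acidic conditions and is not stored.

Step 8
Reactants: 14 alpha-aryl aldehyde
Product: 15 (3R,4R)-1,1-dibromo-3-[3,5-bis(TIPSO)phenyl]-4-(TBSO)-4-[4-(TIPSO)phenyl]but-1-ene
Conditions: CBr4, PPh3, Zn dust, CH2Cl2, rt (reagent preformed); then 14, 0 °C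
Reagents that add atoms: carbon tetrabromide, BrC(Br)(Br)Br
Why: Ramirez dibromoolefination (first stage of the Corey–Fuchs sequence) with the zinc-generated ylide is a non-basic Wittig-type reaction, so the alpha stereocentre is left untouched.

Step 9
Reactants: 15 1,1-dibromoalkene
Product: 18 (3S,4R)-3-[3,5-bis(TIPSO)phenyl]-4-(TBSO)-1-(TIPSO)-4-[4-(TIPSO)phenyl]but-1-yne, via lithium acetylide 16 (not isolated), via lithium ynolate 17 (not isolated)
Conditions: n-BuLi (2.0 equiv), THF, −78 °C; LiOOt-Bu (from t-BuOOH and LiN(SiMe3)2), −78 to 0 °C; TIPSOTf, −78 to 0 °C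
Reagents that add atoms: lithium tert-butyl peroxide, [Li+].CC(C)(C)O[O-]; triisopropylsilyl triflate, CC(C)[Si](C(C)C)(C(C)C)OS(=O)(=O)C(F)(F)F
Why: Exactly two equivalents of n-BuLi give the lithium acetylide (bromine–lithium exchange, Fritsch–Buttenberg–Wiechell-type 1,2-hydrogen shift, deprotonation), lithium tert-butyl peroxide transfers oxygen to the acetylide carbon to give the ynolate, and the bulky silyl triflate silylates the ynolate on oxygen, while the propargylic C–H keeps its configuration because the base is consumed by more acidic sites.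

Step 10
Reactants: 19 6-hydroxybenzofuran-3(2H)-one
Product: 20 6-(TIPSO)benzofuran-3(2H)-one
Conditions: TIPSCl, imidazole, DMF, rt
Reagents that add atoms: triisopropylsilyl chloride, CC(C)[Si](Cl)(C(C)C)C(C)C
Why: Imidazole-promoted O-silylation of the phenol proceeds under conditions too mild to enolize and self-condense the coumaranone.

Step 11
Reactants: 20 6-(TIPSO)benzofuran-3(2H)-one
Product: 22 6-(TIPSO)benzofuran, via dihydrobenzofuranol 21 (not isolated)
Conditions: NaBH4, MeOH/THF, 0 °C; then 1 M aq. HCl, rt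
Reagents that add atoms: none
Why: Borohydride reduction of the ketone followed by acid-catalysed dehydration of the benzylic alcohol is driven by aromatization to the benzofuran.

Step 12
Reactants: 22 6-(TIPSO)benzofuran; 23 3-ethoxycyclobut-2-enone
Product: 26 3-[6-(TIPSO)benzofuran-2-yl]cyclobut-2-enone, via 2-lithiobenzofuran 24 (not isolated), via lithium alkoxide adduct 25 (not isolated)
Conditions: n-BuLi, THF, −78 °C; 23, −78 °C; then 1 M aq. HCl, 0 °C to rt
Reagents that add atoms: water, O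
Why: Benzofuran is lithiated at C2 (the most acidic position, next to the ring oxygen), the aryllithium adds 1,2 to the vinylogous ester, and aqueous acid ionizes the tertiary allylic alcohol and hydrolyses the enol ether with carbonyl transposition, the standard way to 3-substituted cyclobutenones.

Step 13
Reactants: 18 chiral triisopropylsiloxyalkyne; 26 3-[6-(TIPSO)benzofuran-2-yl]cyclobut-2-enone
Product: 31 2-{(1S,2R)-1-[3,5-bis(TIPSO)phenyl]-2-(TBSO)-2-[4-(TIPSO)phenyl]ethyl}-3-(TIPSO)-5-[6-(TIPSO)benzofuran-2-yl]phenol, via vinylketene 27 (not isolated), via 4-vinylcyclobutenone 28 (not isolated), via dienylketene 29 (not isolated), via cyclohexadienone 30 (not isolated)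
Conditions: toluene (degassed), 80 °C then 110 °C, near-equimolar partners, no additive
Reagents that add atoms: none
Why: Heating opens 26 by a 4-electron electrocyclic reaction to vinylketene 27, which adds to the electron-rich alkyne 18 in a regiospecific ketene–alkyne [2+2] cycloaddition to give 28; a second 4-electron opening gives dienylketene 29, 6-electron electrocyclization gives 30, and tautomerization gives phenol 31. The closest known reaction type is the Danheiser benzannulation of cyclobutenones with triisopropylsiloxyalkynes to resorcinol monosilyl ethers, which tolerates a propargylic stereocentre on the alkyne. The one ring closed is the central benzene ring: the [2+2] union makes C3a–C7a and C4–C5 (dihydrobenzofuran numbering) and the 6-electron electrocyclic closure makes C7–C7a. No stereocentre is created, since the sp3 carbon of 28 disappears on ring opening and the two side-chain stereocentres are spectators under neutral, reagent-free conditions. The selectivity needed is the regiochemistry of the [2+2] step, secured by the siloxy group, which makes the alkyne carbon bearing the side chain nucleophilic toward the ketene carbonyl carbon; this puts the side chain between the two oxygens and the benzofuranyl group para to it, and the local symmetry of the ring makes it irrelevant which oxygen emerges as the free phenol.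

Step 14
Reactants: 31 resorcinol monosilyl ether
Product: 32 (2S,3S)-3-[3,5-bis(TIPSO)phenyl]-4-(TIPSO)-6-[6-(TIPSO)benzofuran-2-yl]-2-[4-(TIPSO)phenyl]-2,3-dihydrobenzofuran
Conditions: CF3CO2H, CH2Cl2 (high dilution), −20 to 0 °C; NaHCO3 quench
Reagents that add atoms: none
Why: Acid-promoted loss of silanol from the benzylic silyl ether gives a cation stabilized by the para silyloxy group (SN1 etherification), which the one adjacent free phenol traps in a 5-exo-trig closure that places the C2 aryl group trans to the C3 aryl group, so C2 becomes S under control by C3, the same isomer that direct displacement with inversion would give.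

Step 15
Reactants: 32 pentakis-TIPS dihydrobenzofuran
Product: 33 (2S,3S)-3-(3,5-dihydroxyphenyl)-6-(6-hydroxybenzofuran-2-yl)-2-(4-hydroxyphenyl)-2,3-dihydrobenzofuran-4-ol
Conditions: Bu4NF, AcOH, THF, 0 °C to rt
Reagents that add atoms: none
Why: Fluoride-mediated desilylation cleaves all five aryl silyl ethers, and the acetic acid buffer keeps the phenols protonated so that no phenoxide can open the dihydrofuran through a quinone methide.

**Compound list**

1 | 3,5-dihydroxyphenylacetic acid | OC(=O)Cc1cc(O)cc(O)c1 | starting material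
2 | triisopropylsilyl [3,5-bis(TIPSO)phenyl]acetate | CC(C)[Si](C(C)C)(C(C)C)OC(=O)Cc1cc(O[Si](C(C)C)(C(C)C)C(C)C)cc(O[Si](C(C)C)(C(C)C)C(C)C)c1 | intermediate
3 | [3,5-bis(TIPSO)phenyl]acetic acid | OC(=O)Cc1cc(O[Si](C(C)C)(C(C)C)C(C)C)cc(O[Si](C(C)C)(C(C)C)C(C)C)c1 | intermediate
4 | (R)-4-benzyl-2-oxazolidinone | O=C1OC[C@@H](Cc2ccccc2)N1 | starting material
5 | [3,5-bis(TIPSO)phenyl]acetic pivalic anhydride | CC(C)(C)C(=O)OC(=O)Cc1cc(O[Si](C(C)C)(C(C)C)C(C)C)cc(O[Si](C(C)C)(C(C)C)C(C)C)c1 | intermediate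
6 | (R)-4-benzyl-3-{[3,5-bis(TIPSO)phenyl]acetyl}-2-oxazolidinone | O=C1OC[C@@H](Cc2ccccc2)N1C(=O)Cc1cc(O[Si](C(C)C)(C(C)C)C(C)C)cc(O[Si](C(C)C)(C(C)C)C(C)C)c1 | intermediate
7 | 4-hydroxybenzaldehyde | O=Cc1ccc(O)cc1 | starting material
8 | 4-(TIPSO)benzaldehyde | O=Cc1ccc(O[Si](C(C)C)(C(C)C)C(C)C)cc1 | intermediate
9 | (Z)-dibutylboron enolate of 6 | O=C1OC[C@@H](Cc2ccccc2)N1/C(OB(CCCC)CCCC)=C/c1cc(O[Si](C(C)C)(C(C)C)C(C)C)cc(O[Si](C(C)C)(C(C)C)C(C)C)c1 | intermediate
10 | O-dibutylboryl aldolate of 11 | O=C1OC[C@@H](Cc2ccccc2)N1C(=O)[C@@H]([C@@H](OB(CCCC)CCCC)c1ccc(O[Si](C(C)C)(C(C)C)C(C)C)cc1)c1cc(O[Si](C(C)C)(C(C)C)C(C)C)cc(O[Si](C(C)C)(C(C)C)C(C)C)c1 | intermediate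
11 | (R)-4-benzyl-3-{(2R,3R)-2-[3,5-bis(TIPSO)phenyl]-3-hydroxy-3-[4-(TIPSO)phenyl]propanoyl}-2-oxazolidinone | O=C1OC[C@@H](Cc2ccccc2)N1C(=O)[C@@H]([C@@H](O)c1ccc(O[Si](C(C)C)(C(C)C)C(C)C)cc1)c1cc(O[Si](C(C)C)(C(C)C)C(C)C)cc(O[Si](C(C)C)(C(C)C)C(C)C)c1 | intermediate
12 | (R)-4-benzyl-3-{(2R,3R)-2-[3,5-bis(TIPSO)phenyl]-3-(TBSO)-3-[4-(TIPSO)phenyl]propanoyl}-2-oxazolidinone | O=C1OC[C@@H](Cc2ccccc2)N1C(=O)[C@@H]([C@@H](O[Si](C)(C)C(C)(C)C)c1ccc(O[Si](C(C)C)(C(C)C)C(C)C)cc1)c1cc(O[Si](C(C)C)(C(C)C)C(C)C)cc(O[Si](C(C)C)(C(C)C)C(C)C)c1 | intermediate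
13 | (2S,3R)-2-[3,5-bis(TIPSO)phenyl]-3-(TBSO)-3-[4-(TIPSO)phenyl]propan-1-ol | OC[C@@H]([C@@H](O[Si](C)(C)C(C)(C)C)c1ccc(O[Si](C(C)C)(C(C)C)C(C)C)cc1)c1cc(O[Si](C(C)C)(C(C)C)C(C)C)cc(O[Si](C(C)C)(C(C)C)C(C)C)c1 | intermediate
14 | (2R,3R)-2-[3,5-bis(TIPSO)phenyl]-3-(TBSO)-3-[4-(TIPSO)phenyl]propanal | O=C[C@@H]([C@@H](O[Si](C)(C)C(C)(C)C)c1ccc(O[Si](C(C)C)(C(C)C)C(C)C)cc1)c1cc(O[Si](C(C)C)(C(C)C)C(C)C)cc(O[Si](C(C)C)(C(C)C)C(C)C)c1 | intermediate
15 | (3R,4R)-1,1-dibromo-3-[3,5-bis(TIPSO)phenyl]-4-(TBSO)-4-[4-(TIPSO)phenyl]but-1-ene | BrC(Br)=C[C@@H]([C@@H](O[Si](C)(C)C(C)(C)C)c1ccc(O[Si](C(C)C)(C(C)C)C(C)C)cc1)c1cc(O[Si](C(C)C)(C(C)C)C(C)C)cc(O[Si](C(C)C)(C(C)C)C(C)C)c1 | intermediate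
16 | lithium (3S,4R)-3-[3,5-bis(TIPSO)phenyl]-4-(TBSO)-4-[4-(TIPSO)phenyl]but-1-yn-1-ide | [Li]C#C[C@@H]([C@@H](O[Si](C)(C)C(C)(C)C)c1ccc(O[Si](C(C)C)(C(C)C)C(C)C)cc1)c1cc(O[Si](C(C)C)(C(C)C)C(C)C)cc(O[Si](C(C)C)(C(C)C)C(C)C)c1 | intermediate
17 | lithium (3S,4R)-3-[3,5-bis(TIPSO)phenyl]-4-(TBSO)-4-[4-(TIPSO)phenyl]but-1-yn-1-olate | [Li]OC#C[C@@H]([C@@H](O[Si](C)(C)C(C)(C)C)c1ccc(O[Si](C(C)C)(C(C)C)C(C)C)cc1)c1cc(O[Si](C(C)C)(C(C)C)C(C)C)cc(O[Si](C(C)C)(C(C)C)C(C)C)c1 | intermediate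
18 | (3S,4R)-3-[3,5-bis(TIPSO)phenyl]-4-(TBSO)-1-(TIPSO)-4-[4-(TIPSO)phenyl]but-1-yne | CC(C)[Si](C(C)C)(C(C)C)OC#C[C@@H]([C@@H](O[Si](C)(C)C(C)(C)C)c1ccc(O[Si](C(C)C)(C(C)C)C(C)C)cc1)c1cc(O[Si](C(C)C)(C(C)C)C(C)C)cc(O[Si](C(C)C)(C(C)C)C(C)C)c1 | intermediate
19 | 6-hydroxybenzofuran-3(2H)-one | O=C1COc2cc(O)ccc12 | starting material
20 | 6-(TIPSO)benzofuran-3(2H)-one | O=C1COc2cc(O[Si](C(C)C)(C(C)C)C(C)C)ccc12 | intermediate
21 | 6-(TIPSO)-2,3-dihydrobenzofuran-3-ol (racemic) | OC1COc2cc(O[Si](C(C)C)(C(C)C)C(C)C)ccc12 | intermediate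
22 | 6-(TIPSO)benzofuran | CC(C)[Si](C(C)C)(C(C)C)Oc1ccc2ccoc2c1 | intermediate
23 | 3-ethoxycyclobut-2-enone | CCOC1=CC(=O)C1 | starting material
24 | 2-lithio-6-(TIPSO)benzofuran | [Li]c1cc2ccc(O[Si](C(C)C)(C(C)C)C(C)C)cc2o1 | intermediate
25 | lithium 3-ethoxy-1-[6-(TIPSO)benzofuran-2-yl]cyclobut-2-en-1-olate | CCOC1=CC(O[Li])(c2cc3ccc(O[Si](C(C)C)(C(C)C)C(C)C)cc3o2)C1 | intermediate
26 | 3-[6-(TIPSO)benzofuran-2-yl]cyclobut-2-enone | O=C1C=C(c2cc3ccc(O[Si](C(C)C)(C(C)C)C(C)C)cc3o2)C1 | intermediate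
27 | 3-[6-(TIPSO)benzofuran-2-yl]buta-1,3-dien-1-one (vinylketene) | O=C=CC(=C)c1cc2ccc(O[Si](C(C)C)(C(C)C)C(C)C)cc2o1 | intermediate
28 | 4-vinylcyclobutenone: cyclobut-2-enone with the 1,2-diarylethyl side chain on C2, TIPSO on C3 and the 1-(benzofuranyl)vinyl group on C4 (both C4 epimers; side-chain centres as in 18) | O=C5C([C@@H]([C@@H](O[Si](C)(C)C(C)(C)C)c1ccc(O[Si](C(C)C)(C(C)C)C(C)C)cc1)c1cc(O[Si](C(C)C)(C(C)C)C(C)C)cc(O[Si](C(C)C)(C(C)C)C(C)C)c1)=C(O[Si](C(C)C)(C(C)C)C(C)C)C5C(=C)c1cc2ccc(O[Si](C(C)C)(C(C)C)C(C)C)cc2o1 | intermediate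
29 | dienylketene: 2-(side chain)-3-(TIPSO)-5-(benzofuranyl)hexa-1,3,5-trien-1-one with the cisoid 3,4-double bond | O=C=C([C@@H]([C@@H](O[Si](C)(C)C(C)(C)C)c1ccc(O[Si](C(C)C)(C(C)C)C(C)C)cc1)c1cc(O[Si](C(C)C)(C(C)C)C(C)C)cc(O[Si](C(C)C)(C(C)C)C(C)C)c1)/C(O[Si](C(C)C)(C(C)C)C(C)C)=C\C(=C)c1cc2ccc(O[Si](C(C)C)(C(C)C)C(C)C)cc2o1 | intermediate
30 | cyclohexa-2,4-dienone: 2-(side chain)-3-(TIPSO)-5-(benzofuranyl)cyclohexa-2,4-dien-1-one | O=C5CC(c1cc2ccc(O[Si](C(C)C)(C(C)C)C(C)C)cc2o1)=CC(O[Si](C(C)C)(C(C)C)C(C)C)=C5[C@@H]([C@@H](O[Si](C)(C)C(C)(C)C)c1ccc(O[Si](C(C)C)(C(C)C)C(C)C)cc1)c1cc(O[Si](C(C)C)(C(C)C)C(C)C)cc(O[Si](C(C)C)(C(C)C)C(C)C)c1 | intermediate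
31 | 2-{(1S,2R)-1-[3,5-bis(TIPSO)phenyl]-2-(TBSO)-2-[4-(TIPSO)phenyl]ethyl}-3-(TIPSO)-5-[6-(TIPSO)benzofuran-2-yl]phenol | Oc1cc(-c2cc3ccc(O[Si](C(C)C)(C(C)C)C(C)C)cc3o2)cc(O[Si](C(C)C)(C(C)C)C(C)C)c1[C@@H]([C@@H](O[Si](C)(C)C(C)(C)C)c1ccc(O[Si](C(C)C)(C(C)C)C(C)C)cc1)c1cc(O[Si](C(C)C)(C(C)C)C(C)C)cc(O[Si](C(C)C)(C(C)C)C(C)C)c1 | intermediate
32 | (2S,3S)-3-[3,5-bis(TIPSO)phenyl]-4-(TIPSO)-6-[6-(TIPSO)benzofuran-2-yl]-2-[4-(TIPSO)phenyl]-2,3-dihydrobenzofuran | CC(C)[Si](C(C)C)(C(C)C)Oc1ccc([C@H]2Oc3cc(-c4cc5ccc(O[Si](C(C)C)(C(C)C)C(C)C)cc5o4)cc(O[Si](C(C)C)(C(C)C)C(C)C)c3[C@@H]2c2cc(O[Si](C(C)C)(C(C)C)C(C)C)cc(O[Si](C(C)C)(C(C)C)C(C)C)c2)cc1 | intermediate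
33 | (2S,3S)-3-(3,5-dihydroxyphenyl)-6-(6-hydroxybenzofuran-2-yl)-2-(4-hydroxyphenyl)-2,3-dihydrobenzofuran-4-ol (CNP0112262.1) | Oc1ccc([C@H]2Oc3cc(-c4cc5ccc(O)cc5o4)cc(O)c3[C@@H]2c2cc(O)cc(O)c2)cc1 | target

**Count and risks**

Total: 15 steps. Longest linear sequence: 11 steps (steps 1, 2, 4, 5, 6, 7, 8, 9, 13, 14, 15).

Steps most likely to fail:

Step 13 (benzannulation). The [2+2] addition of the bulky, branched siloxyalkyne to the vinylketene may be slow at the temperature needed to open the cyclobutenone, so the ketene could be lost to oligomerization or to acylation of the product phenol. The fallback is the diazo ketone variant of the benzannulation, which makes the same vinylketene at room temperature by photochemical Wolff rearrangement. It sets out from lithiobenzofuran 24 and comes back to the route at vinylketene 27. Addition of 24 to excess butane-2,3-dione at −78 °C should give 3-hydroxy-3-[6-(TIPSO)benzofuran-2-yl]butan-2-one F1. Dehydration with the Burgess reagent should give 3-[6-(TIPSO)benzofuran-2-yl]but-3-en-2-one F2. Enolization with LiN(SiMe3)2 and acylation with 2,2,2-trifluoroethyl trifluoroacetate should give the trifluoroacetyl diketone 1,1,1-trifluoro-5-[6-(TIPSO)benzofuran-2-yl]hex-5-ene-2,4-dione F3, which is treated without isolation with MsN3, Et3N and water in MeCN (detrifluoroacetylative diazo transfer) to give 1-diazo-3-[6-(TIPSO)benzofuran-2-yl]but-3-en-2-one F4. Irradiation of a slight excess of F4 with alkyne 18 in CH2Cl2 at room temperature releases 27 slowly and at low stationary concentration, and brief heating in toluene then completes the cascade to 31.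

Step 14 (ring closure). The benzylic cation may lose the doubly benzylic C3 proton to give a triarylethene, and reprotonation would erode the C3 configuration; prolonged acid could also strip aryl silyl ethers. The fallback replaces cation chemistry by a displacement. It sets out from 31 and comes back at 32. Buffered HF·pyridine in THF/pyridine at 0 °C should remove the secondary alkyl TBS ether while the aryl TIPS ethers, slow to cleave under acidic fluoride, remain, giving the free carbinol 2-{(1S,2R)-1-[3,5-bis(TIPSO)phenyl]-2-hydroxy-2-[4-(TIPSO)phenyl]ethyl}-3-(TIPSO)-5-[6-(TIPSO)benzofuran-2-yl]phenol F5. Intramolecular Mitsunobu etherification of F5 (PPh3, DIAD, THF, 0 °C) should then close the ring with inversion at the carbinol carbon, giving the same trans (2S,3S) compound 32.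

Step 8 (dibromoolefination). The alpha-aryl aldehyde may epimerize or eliminate silanol during the comparatively slow Wittig-type reaction of a hindered aldehyde, and zinc or phosphonium bromides may attack the benzylic silyl ether. The fallback is a Colvin homologation, which bypasses 15. It sets out from aldehyde 14 and comes back at lithium acetylide 16. Lithiated trimethylsilyldiazomethane (TMSCHN2, n-BuLi, THF, −78 to 0 °C) adds to the aldehyde within minutes at low temperature and, through an alkylidene carbene and 1,2-hydrogen shift, should give the terminal alkyne (3R,4R)-3-[3,5-bis(TIPSO)phenyl]-4-(TBSO)-4-[4-(TIPSO)phenyl]but-1-yne F6. Deprotonation of F6 with LiN(SiMe3)2 at −78 °C gives 16, from which step 9 continues with the peroxide oxidation.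

Further compounds
F1 | step 13 | 3-hydroxy-3-[6-(TIPSO)benzofuran-2-yl]butan-2-one (racemic) | CC(=O)C(C)(O)c1cc2ccc(O[Si](C(C)C)(C(C)C)C(C)C)cc2o1
F2 | step 13 | 3-[6-(TIPSO)benzofuran-2-yl]but-3-en-2-one | CC(=O)C(=C)c1cc2ccc(O[Si](C(C)C)(C(C)C)C(C)C)cc2o1
F3 | step 13 | 1,1,1-trifluoro-5-[6-(TIPSO)benzofuran-2-yl]hex-5-ene-2,4-dione | O=C(CC(=O)C(F)(F)F)C(=C)c1cc2ccc(O[Si](C(C)C)(C(C)C)C(C)C)cc2o1
F4 | step 13 | 1-diazo-3-[6-(TIPSO)benzofuran-2-yl]but-3-en-2-one | [N-]=[N+]=CC(=O)C(=C)c1cc2ccc(O[Si](C(C)C)(C(C)C)C(C)C)cc2o1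
F5 | step 14 | 2-{(1S,2R)-1-[3,5-bis(TIPSO)phenyl]-2-hydroxy-2-[4-(TIPSO)phenyl]ethyl}-3-(TIPSO)-5-[6-(TIPSO)benzofuran-2-yl]phenol | Oc1cc(-c2cc3ccc(O[Si](C(C)C)(C(C)C)C(C)C)cc3o2)cc(O[Si](C(C)C)(C(C)C)C(C)C)c1[C@@H]([C@@H](O)c1ccc(O[Si](C(C)C)(C(C)C)C(C)C)cc1)c1cc(O[Si](C(C)C)(C(C)C)C(C)C)cc(O[Si](C(C)C)(C(C)C)C(C)C)c1
F6 | step 8 | (3R,4R)-3-[3,5-bis(TIPSO)phenyl]-4-(TBSO)-4-[4-(TIPSO)phenyl]but-1-yne | C#C[C@@H]([C@@H](O[Si](C)(C)C(C)(C)C)c1ccc(O[Si](C(C)C)(C(C)C)C(C)C)cc1)c1cc(O[Si](C(C)C)(C(C)C)C(C)C)cc(O[Si](C(C)C)(C(C)C)C(C)C)c1
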